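Atom numbering of the target: C1 is the O–CH2 carbon of the ester, C16 the branched carbon, C17–C18 the ethyl end.

## Analysis of the target

Gentiside F is (16S)-16-methyloctadecyl 2,3-dihydroxybenzoate: an unbranched C18 primary alkyl chain with one methyl branch at C16, esterified with 2,3-dihydroxybenzoic acid. The benzene ring is the only ring, so nothing has to be cyclised. C16 is the only stereocenter and it is S. Its four substituents are hydrogen, methyl, ethyl (C17–C18) and a chain of fifteen methylenes, so no heteroatom nearby can direct a reagent and there is no second center to relate it to. The sensitive part is the aromatic end: a catechol that is oxidised by air under basic conditions and binds metals, and a salicylate-type ester that can transesterify. Both argue for attaching the acid in the last step. The difficulty lies in one point: making a tertiary carbon whose three carbon substituents differ only in length, in high enantiopurity, in a waxy molecule that cannot be enriched by crystallisation and whose enantiomeric purity is hard even to measure. The strategy rests on C16 being a methyl-bearing carbon between C17 and an unbranched chain. That pattern arises when CH3 and a metal add across a monosubstituted C16=C17 double bond, methyl to C16 and metal to C17. The metal at C17 then becomes a hydroxyl group one carbon from the stereocenter, where it serves for analysis, for enzymatic enrichment and as the point of attachment for C18.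

## Retrosynthetic reasoning

**Ester bond (12 to 10 and 11).** The target 12 is cut at the C1–O ester bond into alcohol 10 and acid 11. This is done last so that the catechol never meets organometallic reagents, fluoride or base. The forward reaction has to acylate a primary alcohol with an acid that carries two free phenols; a redox condensation that uses the large acidity gap between CO2H and the phenolic OH groups does this without phenol protection.

**Silyl ether (10 to 9).** Alcohol 10 comes from silyl ether 9. The C1 oxygen has to be masked from the start, because the chain is built with an organoaluminium reagent and an organomagnesium reagent. A bulky aryl-substituted silyl group survives both, gives the greasy intermediates a chromophore and is removed cleanly at the end.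

**C17–C18 bond (9 to 8 to 7).** The ethyl end of 9 is cut between C17 and C18, which leads to tosylate 8 and then to alcohol 7. The cut is placed here because the key step leaves oxygen on C17; replacing that oxygen by a one-carbon nucleophile under copper catalysis completes the chain. The stereocenter is β to the reacting carbon and carries no acidic hydrogen, so it is not at risk. Alcohol 7 is also the only intermediate with a functional group next to C16. Its conversion into 8 therefore opens with an enzymatic acylation that takes out the minor enantiomer as a non-polar ester, and only the alcohol that remains is sulfonylated. This is the point where the enantiomeric purity is measured and raised.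

**C16–CH3 and C17–O bonds (7 to 4 and 5).** Alcohol 7 is cut at the C16–methyl bond and the C17–O bond at once, giving terminal alkene 4 and trimethylaluminium 5. In the forward direction a chiral zirconocene catalyst adds methyl and aluminium across C16=C17, forming alane 6, and oxidative cleavage of its carbon–aluminium bond gives 7. This disconnection creates the stereocenter and one skeletal bond in one operation, from an alkene that has no stereochemistry and no functional group near the reacting site. It is the only step that has to be selective between enantiotopic faces.

**Alkene and chain (4 to 3 to 2 to 1).** Alkene 4 is the silyl ether of alkenol 3. The C16=C17 bond of 3 is cut by one-carbon olefination back to hydroxy aldehyde 2, and 2 is the half-reduced, ring-opened form of macrolactone 1. Lactone 1 already holds the sixteen chain carbons with the two ends at different oxidation levels. No symmetric diol has to be desymmetrised and no chain has to be assembled from pieces.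

## Alternatives that were turned down

**Alternative 1: ene-reductase on an enal.** The disconnection removes the two hydrogens at C16 and C17, leading back to the trisubstituted enal (2E)-18-hydroxy-3-methyloctadec-2-enal A2. In the forward key step a flavin-dependent ene-reductase of the Old Yellow Enzyme family, with NADPH recycled by glucose dehydrogenase, delivers hydride to the β-carbon and a proton to the α-carbon and gives (3R)-18-hydroxy-3-methyloctadecanal A1.
- For it: enzymes of this class often reduce 3-methyl enals with very high enantioselectivity, the free hydroxyl needs no protection, and no enrichment would be needed. On intrinsic enantioselectivity this alternative is stronger than the chosen key step.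
- Against it: E and Z isomers of such enals commonly give opposite enantiomers and interconvert easily, so A2 must be made and kept geometrically pure. A2 is a C19 amphiphile that dissolves poorly in buffer. An enzyme that accepts a fifteen-carbon β-substituent has to be found by screening. After the reduction the aldehyde carbon (C18 of the target) still has to be deoxygenated to a methyl group beside a free primary alcohol. Building A2 takes a ketone olefination with E/Z separation and a redox adjustment.
- Comparison: more steps on both sides of the key step and a dependence on screening. The chosen route offers in exchange a precursor that is made in three routine steps, a catalyst whose sense of induction can be predicted, and formation of the branch C–C bond in the same step as the stereocenter.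

**Alternative 2: Claisen rearrangement with chirality transfer.** The disconnection cuts C16–C17 and stores the chirality at a C14 carbinol. Heating the allyl vinyl ether ({[(14S,15E)-14-(ethenyloxy)heptadec-15-en-1-yl]oxy}methyl)benzene A4 gives (3S,4E)-18-(benzyloxy)-3-methyloctadec-4-enal A3 through a chair transition state with the long chain equatorial.
- For it: transfer of chirality in such rearrangements is essentially complete and fully predictable, and secondary allylic alcohols can be obtained in very high enantiopurity by asymmetric reduction or by lipase resolution. Lipase resolution is far more selective for secondary carbinols than for the primary alcohol 7. On security of enantiopurity this alternative is stronger.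
- Against it: the stereocenter is made twice, first at C14 and then relayed to C16. A3 carries three features the target does not have: the C14=C15 alkene, the aldehyde at C18 and the benzyl ether. Saturating an alkene that is allylic to the stereocenter over Pd/C risks double-bond migration through C16. Turning the aldehyde into a methyl group costs two or three steps, and the vinyl ether has to be made by Hg(OAc)2-catalysed transvinylation or a similar extra step.
- Comparison: the sequence is several steps longer than the chosen one. The chosen route places the stereocenter directly where it is needed and leaves nothing to erase except one hydroxyl, which is itself put to use.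

**Alternative 3: mixed Kolbe electrolysis.** The disconnection cuts C14–C15, far from the stereocenter. Co-electrolysis of (3S)-3-methylpentanoic acid A6 and 15-(acetyloxy)pentadecanoic acid A7 at a platinum anode in methanol decarboxylates both and couples the two primary radicals to (16S)-16-methyloctadecyl acetate A5.
- For it: this is the shortest route on paper (electrolysis, acetate cleavage, esterification). The stereocenter is bought and not made, and a radical at C15 does not disturb C16. On step count, and on enantiopurity if A6 is pure, this alternative is stronger than the chosen one.
- Against it: a mixed Kolbe coupling is statistical. Both symmetrical dimers form beside A5, and disproportionation and cation-derived products accompany them, so the efficiency based on the valuable chiral acid is inherently limited even with A7 in excess. A6 is not a bulk chemical; it is usually prepared by homologation of a chiral-pool alcohol of variable optical purity, which takes back two or three steps and ties the final enantiopurity to the source. There is no intermediate on which the enantiomeric purity could be checked or raised.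
- Comparison: the chosen route starts from achiral bulk materials, reaches either enantiomer by choice of catalyst, avoids statistical product mixtures and passes through an intermediate (7) that can be analysed and upgraded.

Key step: step 4

Assumption: (−)-(NMI)2ZrCl2 is taken to induce the same sense as with unbranched 1-alkenes (R alcohol after oxidation), and Amano lipase PS to acylate the S enantiomer of 2-methylalkan-1-ols faster; the remote silyl ether is assumed to change neither.

## Route

Step 1
Reactants: 1 16-hexadecanolide (oxacycloheptadecan-2-one)
Product: 2 16-hydroxyhexadecanal
Conditions: i-Bu2AlH (1.1 equiv), CH2Cl2, −78 °C; MeOH, then aq. potassium sodium tartrate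
Reagents that add atoms: none
Why: Partial hydride reduction of a lactone; the tetrahedral aluminium hemiacetal is stable at −78 °C and collapses only on work-up, and because the ring is seventeen-membered the product is the open hydroxy aldehyde, not a lactol.

Step 2
Reactants: 2 16-hydroxyhexadecanal
Product: 3 heptadec-16-en-1-ol
Conditions: Ph3PCH3Br (2.0 equiv), KOt-Bu (1.9 equiv), THF, 0 °C to rt
Reagents that add atoms: methyltriphenylphosphonium bromide, C[P+](c1ccccc1)(c1ccccc1)c1ccccc1.[Br-]
Why: Wittig methylenation of an unhindered aldehyde with a non-stabilised ylide; the free hydroxyl is too weak an acid to quench the ylide irreversibly, and keeping the base below the amount of phosphonium salt leaves no excess alkoxide to enolise the aldehyde.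

Step 3
Reactants: 3 heptadec-16-en-1-ol
Product: 4 tert-butyl(heptadec-16-en-1-yloxy)diphenylsilane
Conditions: TBDPSCl, imidazole, CH2Cl2, rt
Reagents that add atoms: tert-butyl(chloro)diphenylsilane, CC(C)(C)[Si](Cl)(c1ccccc1)c1ccccc1
Why: Imidazole-promoted silylation of a primary alcohol; the tert-butyldiphenylsilyl ether tolerates organoalanes, sulfonylation and Grignard reagents and gives the later intermediates a UV chromophore.

Step 4
Reactants: 4 tert-butyl(heptadec-16-en-1-yloxy)diphenylsilane; 5 trimethylaluminium
Product: 7 (2R)-17-[(tert-butyldiphenylsilyl)oxy]-2-methylheptadecan-1-ol, via (2R)-2-methylalkyl dimethylalane 6 (not isolated)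
Conditions: Me3Al (2.5 equiv), (−)-dichlorobis(1-neomenthylindenyl)zirconium [(−)-(NMI)2ZrCl2] (5 mol %), methylaluminoxane (MeAlO)n (1 equiv), CH2Cl2, 0 °C to rt; then O2, 0 °C to rt; cold 1 M aq. HCl
Reagents that add atoms: dioxygen, O=O
Why: Me3Al methylates (NMI)2ZrCl2 and methylaluminoxane abstracts an anionic ligand, giving a cationic methylzirconocene held in a Zr–Al ion pair; the alkene of 4 inserts into the Zr–CH3 bond with zirconium at the terminal carbon C17 and methyl at C16, and exchange with Me3Al moves the new alkyl group to aluminium as alane 6 and restores Zr–CH3. The closest known reaction type is the zirconium-catalysed asymmetric carboalumination of unactivated monosubstituted alkenes with Me3Al followed by oxidation to 2-methylalkan-1-ols, for which unbranched 1-alkenes with remote silyl ethers are standard substrates. No ring is formed. The one new stereocenter, C2 of 7 (C16 of the target), is fixed in the insertion by the catalyst alone: the two 1-neomenthylindenyl ligands form a chiral pocket that admits the alkyl chain in one orientation, so methyl reaches one enantiotopic face, and the (−)-catalyst is expected to give the R alcohol. Regioselectivity (methyl to the internal carbon) follows from the preference of zirconium for the primary carbon of a monosubstituted alkene; single insertion rather than oligomerisation follows from fast Zr-to-Al transfer under excess Me3Al, and the bulky indenyl ligands and the chlorinated solvent hold back β-hydride transfer and the cyclic zirconacycle pathway. The silyl ether is fifteen carbons from the alkene, binds aluminium only reversibly and should not be cleaved. O2 inserts into the C–Al bond of 6 to give the aluminium alkoxide, which work-up frees as 7; C17 is not stereogenic and C16 is not touched. Face selectivity is the weak point, since the alkene has only a methylene chain beside it, and an enantiomeric excess well short of complete should be expected, which is why step 5 opens with an enzymatic enrichment.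

Step 5
Reactants: 7 (2R)-17-[(tert-butyldiphenylsilyl)oxy]-2-methylheptadecan-1-ol
Product: 8 (2R)-17-[(tert-butyldiphenylsilyl)oxy]-2-methylheptadecyl 4-methylbenzenesulfonate
Conditions: Amano lipase PS, vinyl acetate, THF, rt, to partial conversion; filter, concentrate; then TsCl, Et3N, DMAP (cat.), CH2Cl2, 0 °C to rt; chromatography
Reagents that add atoms: 4-methylbenzenesulfonyl chloride, Cc1ccc(cc1)S(=O)(=O)Cl
Why: Lipase-catalysed kinetic resolution by irreversible transesterification, followed in the same operation by sulfonylation of a primary alcohol at oxygen: the enzyme acetylates the faster-reacting S enantiomer (and any unbranched alcohol left from hydroalumination), so the minor enantiomer is locked as an acetate that TsCl cannot touch, and only the free R alcohol becomes the tosylate, with no bond to the stereocenter made or broken. The enzymatic stage is followed by Mosher ester analysis or chiral HPLC of aliquots of 7 and stopped when the residual alcohol should be enantiomerically pure; the acetate is less polar than the sulfonate and is removed on silica.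

Step 6
Reactants: 8 (2R)-17-[(tert-butyldiphenylsilyl)oxy]-2-methylheptadecyl 4-methylbenzenesulfonate
Product: 9 tert-butyl{[(16S)-16-methyloctadecyl]oxy}diphenylsilane
Conditions: CH3MgBr (4 equiv), Li2CuCl4 (5 mol %), THF, −78 °C to rt
Reagents that add atoms: methylmagnesium bromide, C[Mg]Br
Why: Copper-catalysed cross-coupling of a Grignard reagent with a primary tosylate (Kochi-type coupling); the methylcuprate formed in situ displaces the sulfonate at C17 in an SN2 process, and the β stereocenter, which has no acidic hydrogen, is untouched. The descriptor changes from R to S only because CH2OTs becomes an ethyl group of lower priority than the long chain.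

Step 7
Reactants: 9 tert-butyl{[(16S)-16-methyloctadecyl]oxy}diphenylsilane
Product: 10 (16S)-16-methyloctadecan-1-ol
Conditions: n-Bu4NF, THF, rt; aq. NH4Cl
Reagents that add atoms: none
Why: Fluoride-induced cleavage of a silyl ether, driven by the strength of the Si–F bond; the saturated chain has no other reactive site.

Step 8
Reactants: 10 (16S)-16-methyloctadecan-1-ol; 11 2,3-dihydroxybenzoic acid
Product: 12 Gentiside F [(16S)-16-methyloctadecyl 2,3-dihydroxybenzoate]
Conditions: PPh3, DIAD, THF, 0 °C to rt, under argon
Reagents that add atoms: none
Why: Mitsunobu esterification; the phosphine–azodicarboxylate betaine is protonated by the carboxylic acid, which is several pKa units more acidic than either phenol, and the carboxylate displaces the alkoxyphosphonium group of the primary alcohol, so phenolic acids are esterified at CO2H without protection. C1 is not stereogenic, so the inversion has no consequence.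

## Compound list

1 | 16-hexadecanolide (oxacycloheptadecan-2-one) | O=C1CCCCCCCCCCCCCCCO1 | starting material
2 | 16-hydroxyhexadecanal | O=CCCCCCCCCCCCCCCCO | intermediate
3 | heptadec-16-en-1-ol | C=CCCCCCCCCCCCCCCCO | intermediate
4 | tert-butyl(heptadec-16-en-1-yloxy)diphenylsilane | C=CCCCCCCCCCCCCCCCO[Si](c1ccccc1)(c1ccccc1)C(C)(C)C | intermediate
5 | trimethylaluminium | C[Al](C)C | starting material
6 | [(2R)-17-[(tert-butyldiphenylsilyl)oxy]-2-methylheptadecyl]dimethylalane | C[Al](C)C[C@H](C)CCCCCCCCCCCCCCCO[Si](c1ccccc1)(c1ccccc1)C(C)(C)C | intermediate
7 | (2R)-17-[(tert-butyldiphenylsilyl)oxy]-2-methylheptadecan-1-ol | OC[C@H](C)CCCCCCCCCCCCCCCO[Si](c1ccccc1)(c1ccccc1)C(C)(C)C | intermediate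
8 | (2R)-17-[(tert-butyldiphenylsilyl)oxy]-2-methylheptadecyl 4-methylbenzenesulfonate | Cc1ccc(cc1)S(=O)(=O)OC[C@H](C)CCCCCCCCCCCCCCCO[Si](c1ccccc1)(c1ccccc1)C(C)(C)C | intermediate
9 | tert-butyl{[(16S)-16-methyloctadecyl]oxy}diphenylsilane | CC[C@H](C)CCCCCCCCCCCCCCCO[Si](c1ccccc1)(c1ccccc1)C(C)(C)C | intermediate
10 | (16S)-16-methyloctadecan-1-ol | CC[C@H](C)CCCCCCCCCCCCCCCO | intermediate
11 | 2,3-dihydroxybenzoic acid | O=C(O)c1cccc(O)c1O | starting material
12 | Gentiside F [(16S)-16-methyloctadecyl 2,3-dihydroxybenzoate] | CC[C@H](C)CCCCCCCCCCCCCCCOC(=O)c1cccc(O)c1O | target

## Step count and least certain steps

Total: 8 steps. Longest linear sequence: 8 steps, from 1 to 12; the acid 11 enters in the last step.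

**Step 4 (key step).** The most likely failure is poor discrimination between the two alkene faces, because the substrate offers the catalyst only a methylene chain next to the double bond. In addition, β-hydride transfer at zirconium can lead to hydroalumination instead of methylalumination, which would give an unbranched alcohol beside 7. The fallback replaces catalyst control by auxiliary control; it sets out from 4 and returns at 7. Hydroboration of 4 with 9-borabicyclononane and oxidation with H2O2/NaOH would give 17-[(tert-butyldiphenylsilyl)oxy]heptadecan-1-ol F1. Oxidation with TEMPO/NaOCl/NaClO2 in buffered acetonitrile would give 17-[(tert-butyldiphenylsilyl)oxy]heptadecanoic acid F2. Activation as the mixed pivalic anhydride and acylation of lithiated (4R)-4-benzyl-1,3-oxazolidin-2-one would give (4R)-4-benzyl-3-{17-[(tert-butyldiphenylsilyl)oxy]heptadecanoyl}-1,3-oxazolidin-2-one F3. Its chelated Z sodium enolate (NaN(SiMe3)2, THF, −78 °C) would be methylated with CH3I on the face away from the benzyl group, giving (4R)-4-benzyl-3-{(2R)-17-[(tert-butyldiphenylsilyl)oxy]-2-methylheptadecanoyl}-1,3-oxazolidin-2-one F4, which is freed from its minor diastereomer by chromatography. Reduction with LiBH4 then releases 7. The enzymatic stage of step 5 is not needed in that case, and 7 is tosylated directly.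

**Step 5.** The most likely failure is low discrimination between the enantiomers by the enzyme. The acylated oxygen is one carbon from the stereocenter, which differs only in methyl against a long chain, so reaching high purity could cost much of the alcohol; slow turnover of a waxy substrate is also possible. A lesser concern is incomplete separation of the acetate from 8; any acetate carried forward would be cleaved by the Grignard reagent of step 6 to a polar alcohol that is far from 9 on silica. The fallback is a covalent resolution; it sets out from 7 of insufficient purity and returns to 7, which is then tosylated without the enzymatic stage. Oxidation with TEMPO/NaOCl/NaClO2 under buffered conditions would give (2R)-17-[(tert-butyldiphenylsilyl)oxy]-2-methylheptadecanoic acid F5. Acylation of (4R)-4-benzyl-1,3-oxazolidin-2-one (pivaloyl chloride, Et3N, LiCl) would give (4R)-4-benzyl-3-{(2R)-17-[(tert-butyldiphenylsilyl)oxy]-2-methylheptadecanoyl}-1,3-oxazolidin-2-one F4 together with its epimer (4R)-4-benzyl-3-{(2S)-17-[(tert-butyldiphenylsilyl)oxy]-2-methylheptadecanoyl}-1,3-oxazolidin-2-one F6. The two diastereomers are separated on silica, and LiBH4 reduction of F4 gives 7.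

**Step 1.** The most likely failure is over-reduction to the diol or incomplete conversion, together with hemiacetal oligomerisation of the hydroxy aldehyde on concentration. The fallback avoids a free hydroxy aldehyde; it sets out from 1 and returns at 4. Aminolysis of 1 with N,O-dimethylhydroxylamine hydrochloride and Me3Al would give 16-hydroxy-N-methoxy-N-methylhexadecanamide F7. Silylation (TBDPSCl, imidazole) would give 16-[(tert-butyldiphenylsilyl)oxy]-N-methoxy-N-methylhexadecanamide F8. i-Bu2AlH at −78 °C would give 16-[(tert-butyldiphenylsilyl)oxy]hexadecanal F9, because the chelated tetrahedral intermediate cannot be reduced further. Wittig methylenation then gives 4.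

**Step 6.** The most likely failure is slow substitution at a β-branched primary carbon, which lets attack of the methyl nucleophile at sulfur (returning the alcohol) and elimination compete. The fallback forms the C17–C18 bond by olefination; it sets out from 7, isolated by chromatography after the enzymatic stage of step 5 in place of tosylation, and returns at 9. Oxidation with Dess–Martin periodinane buffered with NaHCO3 would give (2R)-17-[(tert-butyldiphenylsilyl)oxy]-2-methylheptadecanal F10, which is used at once. Methylenation with the ylide from Ph3PCH3Br and KN(SiMe3)2 at −78 to 0 °C would give tert-butyl{[(16R)-16-methyloctadec-17-en-1-yl]oxy}diphenylsilane F11. Reduction with diimide (4-methylbenzenesulfonohydrazide, NaOAc, aqueous dimethoxyethane, reflux) gives 9. Diimide is chosen because no metal hydride is present that could move the double bond into the stereocenter.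

**Step 8.** The most likely failure is interference of the catechol with the phosphine–azodicarboxylate system (cyclic phosphorane formation, O-alkylation of a phenol, oxidation), which would lower conversion and complicate purification of a product that cannot be crystallised. The fallback separates activation from ester formation; it sets out from 10 and returns at 12. CBr4 and PPh3 in CH2Cl2 would convert 10 into (16S)-1-bromo-16-methyloctadecane F12. F12 then alkylates the monoanion of 11 (KHCO3, DMF, 50 °C, under argon). Only the carboxylate is ionised by hydrogencarbonate, so 12 should form without phenol alkylation.

## Further compounds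

F1 | step 4 | 17-[(tert-butyldiphenylsilyl)oxy]heptadecan-1-ol | OCCCCCCCCCCCCCCCCCO[Si](c1ccccc1)(c1ccccc1)C(C)(C)C
F2 | step 4 | 17-[(tert-butyldiphenylsilyl)oxy]heptadecanoic acid | OC(=O)CCCCCCCCCCCCCCCCO[Si](c1ccccc1)(c1ccccc1)C(C)(C)C
F3 | step 4 | (4R)-4-benzyl-3-{17-[(tert-butyldiphenylsilyl)oxy]heptadecanoyl}-1,3-oxazolidin-2-one | O=C(CCCCCCCCCCCCCCCCO[Si](c1ccccc1)(c1ccccc1)C(C)(C)C)N1[C@H](Cc2ccccc2)COC1=O
F4 | step 4 | (4R)-4-benzyl-3-{(2R)-17-[(tert-butyldiphenylsilyl)oxy]-2-methylheptadecanoyl}-1,3-oxazolidin-2-one | O=C(N1[C@H](Cc2ccccc2)COC1=O)[C@H](C)CCCCCCCCCCCCCCCO[Si](c1ccccc1)(c1ccccc1)C(C)(C)C
F5 | step 5 | (2R)-17-[(tert-butyldiphenylsilyl)oxy]-2-methylheptadecanoic acid | OC(=O)[C@H](C)CCCCCCCCCCCCCCCO[Si](c1ccccc1)(c1ccccc1)C(C)(C)C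
F6 | step 5 | (4R)-4-benzyl-3-{(2S)-17-[(tert-butyldiphenylsilyl)oxy]-2-methylheptadecanoyl}-1,3-oxazolidin-2-one | O=C(N1[C@H](Cc2ccccc2)COC1=O)[C@@H](C)CCCCCCCCCCCCCCCO[Si](c1ccccc1)(c1ccccc1)C(C)(C)C
F7 | step 1 | 16-hydroxy-N-methoxy-N-methylhexadecanamide | CON(C)C(=O)CCCCCCCCCCCCCCCO
F8 | step 1 | 16-[(tert-butyldiphenylsilyl)oxy]-N-methoxy-N-methylhexadecanamide | CON(C)C(=O)CCCCCCCCCCCCCCCO[Si](c1ccccc1)(c1ccccc1)C(C)(C)C
F9 | step 1 | 16-[(tert-butyldiphenylsilyl)oxy]hexadecanal | O=CCCCCCCCCCCCCCCCO[Si](c1ccccc1)(c1ccccc1)C(C)(C)C
F10 | step 6 | (2R)-17-[(tert-butyldiphenylsilyl)oxy]-2-methylheptadecanal | O=C[C@H](C)CCCCCCCCCCCCCCCO[Si](c1ccccc1)(c1ccccc1)C(C)(C)C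
F11 | step 6 | tert-butyl{[(16R)-16-methyloctadec-17-en-1-yl]oxy}diphenylsilane | C=C[C@H](C)CCCCCCCCCCCCCCCO[Si](c1ccccc1)(c1ccccc1)C(C)(C)C
F12 | step 8 | (16S)-1-bromo-16-methyloctadecane | CC[C@H](C)CCCCCCCCCCCCCCCBr
A1 | alternative 1 | (3R)-18-hydroxy-3-methyloctadecanal | O=CC[C@H](C)CCCCCCCCCCCCCCCO
A2 | alternative 1 | (2E)-18-hydroxy-3-methyloctadec-2-enal | O=C/C=C(C)/CCCCCCCCCCCCCCCO
A3 | alternative 2 | (3S,4E)-18-(benzyloxy)-3-methyloctadec-4-enal | O=CC[C@H](C)/C=C/CCCCCCCCCCCCCOCc1ccccc1
A4 | alternative 2 | ({[(14S,15E)-14-(ethenyloxy)heptadec-15-en-1-yl]oxy}methyl)benzene | C=CO[C@H](/C=C/C)CCCCCCCCCCCCCOCc1ccccc1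
A5 | alternative 3 | (16S)-16-methyloctadecyl acetate | CC[C@H](C)CCCCCCCCCCCCCCCOC(C)=O
A6 | alternative 3 | (3S)-3-methylpentanoic acid | CC[C@H](C)CC(=O)O
A7 | alternative 3 | 15-(acetyloxy)pentadecanoic acid | CC(=O)OCCCCCCCCCCCCCCC(=O)O
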